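**Plan**

Numbering: chroman O1, C2, C3, C4, C4a, C5–C8, C8a (ring A aromatic, ring C the pyran), ring B primed.
- Retrosynthesis: the quinone of ring B is first taken back to the 2',4'-diphenol (C5'–O bond). Ring C is then cut at C3–C4 and O1–C8a in one stroke.
- Enabling feature: C3 is benzylic to ring B and carries C2–O1, so O1–C2–C3 is a latent 2-aryloxirane (C3 electrophilic, O1 nucleophilic once opened). C4 and C8a are a benzylic carbon and its ortho ring carbon of ring A, so they map onto an ortho-bromobenzyl magnesium reagent.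
- Forward: benzyl chloride 8 (ring A, four steps) and oxirane 16 (ring B, three steps) are made separately. One flask forms C3–C4 and then closes ring C at O1–C8a. Removal of the methoxymethyl groups and oxidation of ring B finish the route.
- Stereochemistry: the single stereocentre C3 is set as (S) in oxirane 16 by catalyst-controlled transfer hydrogenation of chloroketone 14. SN2 inversion in the key step turns it into (R), and nothing later touches it.

Key step: step 8

Remark: the target is treated as the 2-hydroxy-1,4-benzoquinone tautomer drawn; the 4-hydroxy-1,2-benzoquinone form is the same compound.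

**Route**

Step 1
Reactants: 1 1-bromo-3,5-dimethoxybenzene; 2 1-bromo-3-methylbut-2-ene (prenyl bromide)
Product: 4 5-bromo-1,3-dimethoxy-2-(3-methylbut-2-en-1-yl)benzene, via aryllithium 3 (not isolated)
Conditions: LiN(i-Pr)2, THF, −78 °C; then 2, −78 to 0 °C
Reagents that add atoms: none
Why: Directed ortho-metalation, in which the C–H flanked by the two methoxy groups is the most acidic ring position and the amide base cannot undergo bromine–lithium exchange, followed by SN2 alkylation of aryllithium 3 with the primary allylic bromide.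

Step 2
Reactants: 4 5-bromo-1,3-dimethoxy-2-(3-methylbut-2-en-1-yl)benzene
Product: 6 6-bromo-2,4-dimethoxy-3-(3-methylbut-2-en-1-yl)benzaldehyde, via iminium chloride 5 (not isolated)
Conditions: POCl3, DMF, 0 to 70 °C; then aq NaOAc
Reagents that add atoms: N,N-dimethylformamide CN(C)C=O; water O
Why: Vilsmeier–Haack formylation, for which the only free ring positions of 4 are the two equivalent ones ortho and para to the methoxy groups, so a single aldehyde should result after hydrolysis of iminium 5.

Step 3
Reactants: 6 6-bromo-2,4-dimethoxy-3-(3-methylbut-2-en-1-yl)benzaldehyde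
Product: 7 [6-bromo-2,4-dimethoxy-3-(3-methylbut-2-en-1-yl)phenyl]methanol
Conditions: NaBH4, MeOH/THF, 0 °C
Reagents that add atoms: none
Why: Borohydride reduction of an aryl aldehyde, to which the aryl bromide and the trisubstituted alkene are inert.

Step 4
Reactants: 7 [6-bromo-2,4-dimethoxy-3-(3-methylbut-2-en-1-yl)phenyl]methanol
Product: 8 1-bromo-2-(chloromethyl)-3,5-dimethoxy-4-(3-methylbut-2-en-1-yl)benzene
Conditions: PPh3, CCl4, CH2Cl2, 0 °C to rt; used directly
Reagents that add atoms: tetrachloromethane ClC(Cl)(Cl)Cl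
Why: Appel chlorination under neutral conditions should convert the electron-rich benzylic alcohol into the chloride without acid that could add to the prenyl double bond.

Step 5
Reactants: 9 1,3-bis(methoxymethoxy)benzene; 2 1-bromo-3-methylbut-2-ene
Product: 11 1,3-bis(methoxymethoxy)-2-(3-methylbut-2-en-1-yl)benzene, via aryllithium 10 (not isolated)
Conditions: n-BuLi, THF, 0 °C to rt; then 2, 0 °C
Reagents that add atoms: none
Why: Directed ortho-metalation at the position between the two methoxymethoxy groups, both of which coordinate lithium, followed by SN2 alkylation with the allylic bromide.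

Step 6
Reactants: 11 1,3-bis(methoxymethoxy)-2-(3-methylbut-2-en-1-yl)benzene; 12 2-chloro-N-methoxy-N-methylacetamide
Product: 14 1-[2,4-bis(methoxymethoxy)-3-(3-methylbut-2-en-1-yl)phenyl]-2-chloroethan-1-one, via aryllithium 13 (not isolated)
Conditions: n-BuLi, TMEDA, THF, −20 to 0 °C; then 12, −78 to 0 °C; H2O
Reagents that add atoms: none
Why: A second directed ortho-metalation next to a methoxymethoxy group followed by Weinreb ketone synthesis, in which the chelated tetrahedral adduct prevents over-addition and leaves the C–Cl bond intact.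

Step 7
Reactants: 14 1-[2,4-bis(methoxymethoxy)-3-(3-methylbut-2-en-1-yl)phenyl]-2-chloroethan-1-one
Product: 16 (2S)-2-[2,4-bis(methoxymethoxy)-3-(3-methylbut-2-en-1-yl)phenyl]oxirane, via chlorohydrin 15 (not isolated)
Conditions: RuCl[(R,R)-TsDPEN](p-cymene) (1 mol%), HCO2H/Et3N (5:2), EtOAc, 25 °C; then aq NaOH (2 M), THF, 0 °C to rt; filtered through basic alumina and used at once
Reagents that add atoms: none
Why: Noyori–Ikariya asymmetric transfer hydrogenation of the aryl chloromethyl ketone sets the carbinol centre by catalyst control (the (R,R)-ligand is expected to give the (S)-chlorohydrin 15), and base then closes the oxirane by intramolecular Williamson displacement without touching that centre.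

Step 8
Reactants: 8 1-bromo-2-(chloromethyl)-3,5-dimethoxy-4-(3-methylbut-2-en-1-yl)benzene; 16 (2S)-2-[2,4-bis(methoxymethoxy)-3-(3-methylbut-2-en-1-yl)phenyl]oxirane
Product: 19 (3R)-3-[2,4-bis(methoxymethoxy)-3-(3-methylbut-2-en-1-yl)phenyl]-5,7-dimethoxy-6-(3-methylbut-2-en-1-yl)-3,4-dihydro-2H-chromene, via benzylmagnesium chloride 17 (not isolated), via chloromagnesium alkoxide 18 (not isolated)
Conditions: Mg, 2-MeTHF, 0 °C (8 to 17); 16 (1.1 equiv), CuI (20 mol%), THF, −40 to 0 °C; then 3,4,7,8-tetramethyl-1,10-phenanthroline (40 mol%), toluene, 110 °C (THF distilled off); aq NH4Cl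
Reagents that add atoms: none
Why: Proposed new method: a one-flask formal [3+3] annulation in which benzylmagnesium chloride 17, as its cuprate under CuI catalysis, should open oxirane 16 by SN2 attack at the benzylic carbon C3 (C3–C4 bond), and the chloromagnesium alkoxide 18 so released should pass to copper on heating with the phenanthroline ligand and close ring C by Ullmann-type C–O coupling onto the ortho C–Br bond (O1–C8a bond). The closest known reaction types are the copper-catalysed benzylic ring opening of aryl oxiranes by Grignard reagents and the copper/phenanthroline-catalysed cyclisation of 3-(2-bromoaryl)propan-1-ols to chromans; what is new is their merger on a magnesium alkoxide without isolation. Ring C closes in a six-membered mode, formally 6-exo-trig at C8a, through a seven-membered aryl–copper alkoxide chelate that reductively eliminates. The only new stereocentre, C3, is substrate-controlled: backside attack on the (S)-oxirane gives (R), and the later coupling at the remote aryl carbon cannot disturb it. The step needs (a) magnesium insertion into the benzylic C–Cl and not the aryl C–Br bond of 8, secured by the much higher reactivity of the benzylic chloride at 0 °C, (b) attack at the benzylic and not the terminal oxirane carbon, secured by the 2,4-dialkoxyaryl group on C3 and by the soft cuprate at low temperature, and (c) C–O coupling in preference to reduction of the C–Br bond, secured by using 16 in slight excess so that no Grignard reagent is left when the mixture is heated.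

Step 9
Reactants: 19 (3R)-3-[2,4-bis(methoxymethoxy)-3-(3-methylbut-2-en-1-yl)phenyl]-5,7-dimethoxy-6-(3-methylbut-2-en-1-yl)-3,4-dihydro-2H-chromene
Product: 20 4-[(3R)-5,7-dimethoxy-6-(3-methylbut-2-en-1-yl)-3,4-dihydro-2H-chromen-3-yl]-2-(3-methylbut-2-en-1-yl)benzene-1,3-diol
Conditions: HCl (cat.), MeOH, 25 to 40 °C
Reagents that add atoms: none
Why: Acid-catalysed acetal exchange with methanol should remove both methoxymethyl groups, with dilute acid and moderate temperature chosen so that the prenyl groups do not cyclise onto the freed phenols.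

Step 10
Reactants: 20 4-[(3R)-5,7-dimethoxy-6-(3-methylbut-2-en-1-yl)-3,4-dihydro-2H-chromen-3-yl]-2-(3-methylbut-2-en-1-yl)benzene-1,3-diol
Product: 21 5-[(3R)-5,7-dimethoxy-6-(3-methylbut-2-en-1-yl)-3,4-dihydro-2H-chromen-3-yl]-2-hydroxy-3-(3-methylbut-2-en-1-yl)cyclohexa-2,5-diene-1,4-dione (target)
Conditions: (KSO3)2NO (potassium nitrosodisulfonate), aq KH2PO4, acetone/H2O, rt
Reagents that add atoms: potassium nitrosodisulfonate [K+].[K+].[O]N(S(=O)(=O)[O-])S(=O)(=O)[O-]
Why: Teuber oxidation, in which the nitrosodisulfonate radical abstracts the hydrogen of the 2'-phenol and a second equivalent oxygenates the free para position C5', should give the 2-hydroxy-1,4-benzoquinone of ring B while the fully etherified ring A and the prenyl groups stay untouched.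

**Compound list**

1 | 1-bromo-3,5-dimethoxybenzene | COc1cc(Br)cc(OC)c1 | starting material
2 | 1-bromo-3-methylbut-2-ene (prenyl bromide) | CC(C)=CCBr | starting material
3 | (4-bromo-2,6-dimethoxyphenyl)lithium | [Li]c1c(OC)cc(Br)cc1OC | intermediate
4 | 5-bromo-1,3-dimethoxy-2-(3-methylbut-2-en-1-yl)benzene | COc1cc(Br)cc(OC)c1CC=C(C)C | intermediate
5 | N-{[6-bromo-2,4-dimethoxy-3-(3-methylbut-2-en-1-yl)phenyl]methylidene}-N-methylmethanaminium chloride | C[N+](C)=Cc1c(Br)cc(OC)c(CC=C(C)C)c1OC.[Cl-] | intermediate
6 | 6-bromo-2,4-dimethoxy-3-(3-methylbut-2-en-1-yl)benzaldehyde | O=Cc1c(Br)cc(OC)c(CC=C(C)C)c1OC | intermediate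
7 | [6-bromo-2,4-dimethoxy-3-(3-methylbut-2-en-1-yl)phenyl]methanol | OCc1c(Br)cc(OC)c(CC=C(C)C)c1OC | intermediate
8 | 1-bromo-2-(chloromethyl)-3,5-dimethoxy-4-(3-methylbut-2-en-1-yl)benzene | ClCc1c(Br)cc(OC)c(CC=C(C)C)c1OC | intermediate
9 | 1,3-bis(methoxymethoxy)benzene | COCOc1cccc(OCOC)c1 | starting material
10 | [2,6-bis(methoxymethoxy)phenyl]lithium | [Li]c1c(OCOC)cccc1OCOC | intermediate
11 | 1,3-bis(methoxymethoxy)-2-(3-methylbut-2-en-1-yl)benzene | COCOc1cccc(OCOC)c1CC=C(C)C | intermediate
12 | 2-chloro-N-methoxy-N-methylacetamide | CON(C)C(=O)CCl | starting material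
13 | [2,4-bis(methoxymethoxy)-3-(3-methylbut-2-en-1-yl)phenyl]lithium | [Li]c1ccc(OCOC)c(CC=C(C)C)c1OCOC | intermediate
14 | 1-[2,4-bis(methoxymethoxy)-3-(3-methylbut-2-en-1-yl)phenyl]-2-chloroethan-1-one | O=C(CCl)c1ccc(OCOC)c(CC=C(C)C)c1OCOC | intermediate
15 | (1S)-1-[2,4-bis(methoxymethoxy)-3-(3-methylbut-2-en-1-yl)phenyl]-2-chloroethan-1-ol | COCOc1ccc([C@H](O)CCl)c(OCOC)c1CC=C(C)C | intermediate
16 | (2S)-2-[2,4-bis(methoxymethoxy)-3-(3-methylbut-2-en-1-yl)phenyl]oxirane | COCOc1ccc([C@H]2CO2)c(OCOC)c1CC=C(C)C | intermediate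
17 | {[6-bromo-2,4-dimethoxy-3-(3-methylbut-2-en-1-yl)phenyl]methyl}magnesium chloride | Cl[Mg]Cc1c(Br)cc(OC)c(CC=C(C)C)c1OC | intermediate
18 | chloromagnesium (2R)-2-[2,4-bis(methoxymethoxy)-3-(3-methylbut-2-en-1-yl)phenyl]-3-[6-bromo-2,4-dimethoxy-3-(3-methylbut-2-en-1-yl)phenyl]propan-1-olate | COc1cc(Br)c(C[C@H](c2ccc(OCOC)c(CC=C(C)C)c2OCOC)CO[Mg]Cl)c(OC)c1CC=C(C)C | intermediate
19 | (3R)-3-[2,4-bis(methoxymethoxy)-3-(3-methylbut-2-en-1-yl)phenyl]-5,7-dimethoxy-6-(3-methylbut-2-en-1-yl)-3,4-dihydro-2H-chromene | COc1cc2c(c(OC)c1CC=C(C)C)C[C@H](c1ccc(OCOC)c(CC=C(C)C)c1OCOC)CO2 | intermediate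
20 | 4-[(3R)-5,7-dimethoxy-6-(3-methylbut-2-en-1-yl)-3,4-dihydro-2H-chromen-3-yl]-2-(3-methylbut-2-en-1-yl)benzene-1,3-diol | COc1cc2c(c(OC)c1CC=C(C)C)C[C@H](c1ccc(O)c(CC=C(C)C)c1O)CO2 | intermediate
21 | 5-[(3R)-5,7-dimethoxy-6-(3-methylbut-2-en-1-yl)-3,4-dihydro-2H-chromen-3-yl]-2-hydroxy-3-(3-methylbut-2-en-1-yl)cyclohexa-2,5-diene-1,4-dione (CNP0241224.1) | COc1cc2c(c(OC)c1CC=C(C)C)C[C@H](C1=CC(=O)C(O)=C(CC=C(C)C)C1=O)CO2 | target

**Step count and risks**

Total step count: 10. Longest linear sequence: 7 steps (steps 1, 2, 3, 4, 8, 9, 10).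

Steps most likely to fail:

1. Step 8. Several processes may intervene:
   - magnesium halide may isomerise the electron-rich oxirane to the aldehyde before the cuprate attacks;
   - partial ionisation at C3 may erode the enantiomeric purity;
   - attack may leak to the terminal oxirane carbon, which would lead on to the isomeric 2-arylchroman;
   - Wurtz homocoupling may consume the benzylic chloride during magnesium insertion;
   - the copper alkoxide coupling may stall.

   The fallback sets out from 16 and 8 and returns at 19; it reverses the polarity at C3 and uses known chemistry only. Oxirane 16 is isomerised on purpose by Meinwald rearrangement (InCl3 cat., THF) to 2-[2,4-bis(methoxymethoxy)-3-(3-methylbut-2-en-1-yl)phenyl]acetaldehyde F1. Pinnick oxidation (NaClO2, NaH2PO4, 2-methylbut-2-ene) should give [2,4-bis(methoxymethoxy)-3-(3-methylbut-2-en-1-yl)phenyl]acetic acid F2. This is loaded onto (R)-4-benzyl-1,3-oxazolidin-2-one (pivaloyl chloride, Et3N, LiCl) as the N-acyl oxazolidinone F3. Evans alkylation (NaN(SiMe3)2, THF, −78 °C, then 8) should give the (2R)-benzylated imide F4 under auxiliary control. LiBH4 should then release the (2R)-bromo alcohol F5. Intramolecular Buchwald–Hartwig etherification (Pd(OAc)2, 2-(di-tert-butylphosphino)-1,1'-binaphthyl, Cs2CO3, toluene, 70 °C) should close ring C to 19.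

2. Step 6. Deprotonation may occur at the benzylic and allylic methylene of the prenyl group and not on the ring, or the aryllithium may enolise the chloroacetamide and not add to it. The fallback sets out from 9 and returns at 13 and 14; it fixes the site of metalation with a halogen before the prenyl group is present. Bromination of 9 (NBS, MeCN, 0 °C) should give 1-bromo-2,4-bis(methoxymethoxy)benzene F6. Deprotonation between the two methoxymethoxy groups (LiN(i-Pr)2, THF, −78 °C) and alkylation with 2 should give 1-bromo-2,4-bis(methoxymethoxy)-3-(3-methylbut-2-en-1-yl)benzene F7. Bromine–lithium exchange (n-BuLi, THF, −78 °C), which is much faster than any deprotonation, should deliver aryllithium 13, acylated with 12 to 14 as in the main route.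

3. Step 2. Hydrogen chloride formed under the Vilsmeier conditions may add to, or cyclise, the prenyl group, and substitution at the hindered position between bromine and methoxy may be slow. The fallback sets out from 4 and returns at 6; it replaces electrophilic substitution by metalation. Deprotonation of 4 between bromine and methoxy (LiN(i-Pr)2, THF, −78 °C) should give [6-bromo-2,4-dimethoxy-3-(3-methylbut-2-en-1-yl)phenyl]lithium F8. This is quenched at −78 °C with DMF, before loss of LiBr to an aryne can set in, to give aldehyde 6 after aqueous work-up.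

**Further compounds**

F1 | step 8 | 2-[2,4-bis(methoxymethoxy)-3-(3-methylbut-2-en-1-yl)phenyl]acetaldehyde | O=CCc1ccc(OCOC)c(CC=C(C)C)c1OCOC
F2 | step 8 | [2,4-bis(methoxymethoxy)-3-(3-methylbut-2-en-1-yl)phenyl]acetic acid | OC(=O)Cc1ccc(OCOC)c(CC=C(C)C)c1OCOC
F3 | step 8 | (4R)-4-benzyl-3-{[2,4-bis(methoxymethoxy)-3-(3-methylbut-2-en-1-yl)phenyl]acetyl}-1,3-oxazolidin-2-one | O=C(Cc1ccc(OCOC)c(CC=C(C)C)c1OCOC)N1[C@H](Cc2ccccc2)COC1=O
F4 | step 8 | (4R)-4-benzyl-3-[(2R)-2-[2,4-bis(methoxymethoxy)-3-(3-methylbut-2-en-1-yl)phenyl]-3-[6-bromo-2,4-dimethoxy-3-(3-methylbut-2-en-1-yl)phenyl]propanoyl]-1,3-oxazolidin-2-one | COc1cc(Br)c(C[C@H](c2ccc(OCOC)c(CC=C(C)C)c2OCOC)C(=O)N2[C@H](Cc3ccccc3)COC2=O)c(OC)c1CC=C(C)C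
F5 | step 8 | (2R)-2-[2,4-bis(methoxymethoxy)-3-(3-methylbut-2-en-1-yl)phenyl]-3-[6-bromo-2,4-dimethoxy-3-(3-methylbut-2-en-1-yl)phenyl]propan-1-ol | COc1cc(Br)c(C[C@H](c2ccc(OCOC)c(CC=C(C)C)c2OCOC)CO)c(OC)c1CC=C(C)C
F6 | step 6 | 1-bromo-2,4-bis(methoxymethoxy)benzene | COCOc1ccc(Br)c(OCOC)c1
F7 | step 6 | 1-bromo-2,4-bis(methoxymethoxy)-3-(3-methylbut-2-en-1-yl)benzene | COCOc1ccc(Br)c(OCOC)c1CC=C(C)C
F8 | step 2 | [6-bromo-2,4-dimethoxy-3-(3-methylbut-2-en-1-yl)phenyl]lithium | [Li]c1c(Br)cc(OC)c(CC=C(C)C)c1OC
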